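**Retrosynthetic overview**
1. One disconnection: the alkyl C–O bond of the ester (CO2–CH2). It leads back to 2,3-dihydroxybenzoic acid (1) as the oxygen nucleophile and 1-octadecanol (2) as the carbon electrophile, activated in the flask through the catalyst-derived phosphonium salts 3 and 4; the product is Gentiside E (5).
2. No ring is formed: the only ring, benzene ring A with its 1-carboxyl, 2-hydroxy and 3-hydroxy groups, is bought intact in 1.
3. No protecting groups: selectivity rests on acidity, the carboxyl group (pKa about 2.9) being the only oxygen nucleophile that is ionised. The catalyst, (2-hydroxybenzyl)diphenylphosphine oxide, is bought.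

Assumption: the target SMILES holds no stereocentre and no stereogenic double bond, so the compound is achiral and no stereocontrol is needed.

**Route**

Step 1
Reactants: 1 2,3-dihydroxybenzoic acid (1.2 equiv); 2 1-octadecanol (1.0 equiv)
Product: 5 Gentiside E (octadecyl 2,3-dihydroxybenzoate), via cyclic oxyphosphonium carboxylate 3 (not isolated), via alkoxyphosphonium carboxylate ion pair 4 (not isolated)
Conditions: (2-hydroxybenzyl)diphenylphosphine oxide, Ph2P(O)CH2C6H4-2-OH (15 mol%), xylenes (0.2 M), reflux (about 140 °C), Dean–Stark trap, N2, 24–48 h; then EtOAc, aq. NaHCO3 wash, crystallisation from hexane/EtOAc
Reagents that add atoms: none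
Why: Proposed new method: a redox-neutral phosphine-oxide-catalysed Mitsunobu-type dehydrative O-alkylation, here put for the first time on a hydroxybenzoic acid that carries a free catechol: acid 1 (pKa about 2.9, in the range of the nitrobenzoic acids this catalysis needs, because the 2-hydroxyl hydrogen-bonds the carboxylate) protonates the P=O group of the catalyst, the tethered phenol closes onto phosphorus with loss of water (taken out in the trap) to give the strained five-membered oxyphosphonium salt 3, alcohol 2 opens that ring to alkoxyphosphonium salt 4, and the carboxylate, the only oxygen nucleophile ionised at this acidity (phenol pKa about 9 to 13), attacks the unhindered primary O–CH2 carbon in an SN2 step that forms the ester alkyl C–O bond and gives back the phosphine oxide, phosphorus staying pentavalent throughout; since the carboxyl group is never turned into an acylating agent, the free phenols cannot be acylated to oligoesters; the closest known reaction types are the phosphine-oxide-catalysed dehydrative Mitsunobu esterification of alcohols with strongly acidic nitrobenzoic acids and the stoichiometric Mitsunobu esterification of unprotected phenolic acids, which is selective for the carboxyl group; no stereocentre is formed.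

**Compound list**

1 | 2,3-dihydroxybenzoic acid | O=C(O)c1cccc(O)c1O | starting material
2 | 1-octadecanol (stearyl alcohol) | CCCCCCCCCCCCCCCCCCO | starting material
3 | 2,2-diphenyl-3H-1,2-benzoxaphosphol-2-ium 2,3-dihydroxybenzoate (cyclic oxyphosphonium salt from the catalyst and 1) | C1c2ccccc2O[P+]1(c1ccccc1)c1ccccc1.[O-]C(=O)c1cccc(O)c1O | intermediate
4 | (2-hydroxybenzyl)(octadecyloxy)diphenylphosphonium 2,3-dihydroxybenzoate (ion pair) | CCCCCCCCCCCCCCCCCCO[P+](Cc1ccccc1O)(c1ccccc1)c1ccccc1.[O-]C(=O)c1cccc(O)c1O | intermediate
5 | Gentiside E (octadecyl 2,3-dihydroxybenzoate) | CCCCCCCCCCCCCCCCCCOC(=O)c1cccc(O)c1O | target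

**Count and risks**

Total step count: 1. Longest linear sequence: 1 step.

Steps most likely to fail: the route has one step, so the list holds one entry.

Step 1 (the proposed new step). Ways it can fail:
- Acid 1 may sit at the weak edge of the acidity the catalyst needs, so salt 3 may form slowly.
- Acid 1 dissolves poorly in hot xylenes until it is consumed.
- The catechol may bind the phosphonium centre of 3 or 4 as a spirocyclic pentacoordinate phosphorane and hold back the catalyst.
- Long heating can cost some 1 by decarboxylation or air oxidation, hence N2.

Any acid-autocatalysed Fischer esterification running beside the catalysed path gives the same compound 5 and does no harm, since no stereocentre is at stake.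

Fallback (known chemistry, two steps, a stoichiometric alkyl halide in place of catalytic activation of the alcohol): it sets out from compound 2, which is heated at reflux with 48% aqueous HBr and concentrated H2SO4 to give 1-bromooctadecane F1. F1 (1.0 equiv) is then stirred with 1 (1.2 equiv) and KHCO3 (1.2 equiv) in DMF at 65 °C under N2. Hydrogencarbonate deprotonates only the carboxyl group, and the potassium carboxylate displaces bromide in an SN2 carboxylate alkylation. The fallback comes back to the route at compound 5.

**Further compounds**

F1 | step 1 | 1-bromooctadecane | CCCCCCCCCCCCCCCCCCBr
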